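Labdane numbering is used (ring A: C1–C5, C10; ring B: C5–C10). Ring A is disconnected across C2–C3 and C4–C5 into methacrolein (C3=C4 with C18 and the future C19 carboxyl) and a semicyclic diene, C2=C1–C10=C5, whose C10=C5 bond lies in ring B. One catalytic enantioselective Diels–Alder reaction closes ring A, forms the C2–C3 bond and sets quaternary C4 and C5; it exploits the methacrylic C3–C4(C18)–C19 unit of ring A beside ring-fusion carbon C5. The precursor is achiral 7-ethenyl-1,4-dioxaspiro[4.5]dec-7-ene. Afterwards a cuprate installs the C10 methyl (cis fusion), the enolate is alkylated at C9 with a (R)-3-methylglutarate-derived chain, and C8 is methylenated.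

Key step: step 5

Assumption: compounds 1 and 4 are bought as such, and the (S)-configured oxazaborolidinium ion is taken, by its accepted pre-transition-state model for 2-substituted acroleins, to give the (1'S,8a'R) adduct 10; if the sense proves opposite, the (R)-catalyst is used with nothing else changed.

Step 1
Reactants: 1 methyl hydrogen (R)-3-methylglutarate
Product: 2 methyl (3R)-5-hydroxy-3-methylpentanoate
Conditions: BH3·SMe2, THF, 0 °C → rt; H2O; used crude
Reagents that add atoms: none
Why: Chemoselective borane reduction of the free acid beside the methyl ester; the C13 stereocenter comes unchanged from the chiral pool, and immediate use should avoid lactonisation.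

Step 2
Reactants: 2 methyl (3R)-5-hydroxy-3-methylpentanoate
Product: 3 methyl (3S)-5-iodo-3-methylpentanoate
Conditions: I2, PPh3, imidazole, CH2Cl2, 0 °C → rt
Reagents that add atoms: iodine, II
Why: Appel-type iodination of the primary alcohol (SN2 at C11), which leaves the stereocenter untouched; the descriptor changes to S only because iodine raises the priority of that branch.

Step 3
Reactants: 4 1,4-dioxaspiro[4.5]decan-7-one
Product: 6 1,4-dioxaspiro[4.5]dec-7-en-7-yl trifluoromethanesulfonate, via lithium enolate 5 (not isolated)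
Conditions: LDA, THF, −78 °C; PhNTf2, −78 °C → 0 °C
Reagents that add atoms: N-phenylbis(trifluoromethanesulfonimide), O=S(=O)(N(c1ccccc1)S(=O)(=O)C(F)(F)F)C(F)(F)F
Why: Kinetic deprotonation should occur at the α-methylene remote from the spiro-dioxolane, which shields the other one, and O-sulfonylation of enolate 5 fixes this regiochemistry as the enol triflate.

Step 4
Reactants: 6 1,4-dioxaspiro[4.5]dec-7-en-7-yl trifluoromethanesulfonate; 7 2-ethenyl-4,4,5,5-tetramethyl-1,3,2-dioxaborolane
Product: 8 7-ethenyl-1,4-dioxaspiro[4.5]dec-7-ene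
Conditions: Pd(PPh3)4 (5 mol %), K3PO4, 1,4-dioxane/H2O, 60 °C
Reagents that add atoms: none
Why: Suzuki–Miyaura coupling of the alkenyl triflate with the vinylboronate keeps the ring double bond in place, and the ketal is stable to the basic medium.

Step 5
Reactants: 8 7-ethenyl-1,4-dioxaspiro[4.5]dec-7-ene; 9 methacrolein
Product: 10 (1'S,8a'R)-1'-methyl-2',3',5',7',8',8a'-hexahydro-1'H-spiro[1,3-dioxolane-2,6'-naphthalene]-1'-carbaldehyde (formyl trans to H-8a'; labdane C4 S, C5 R)
Conditions: (S)-3,3-diphenyl-1-(2-methylphenyl)tetrahydro-1H,3H-pyrrolo[1,2-c][1,3,2]oxazaborole (20 mol %), HN(SO2CF3)2 (17 mol %), CH2Cl2, −78 °C → −40 °C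
Reagents that add atoms: none
Why: Lewis acid-catalysed [4+2] cycloaddition (Diels–Alder reaction of a 2-substituted acrolein under chiral oxazaborolidinium catalysis), in which boron-bound s-trans methacrolein adds suprafacially to the s-cis diene C2=C1–C10=C5 of 8. Ring A closes as a six-membered ring by concerted, asynchronous formation of C2–C3 (leading) and C4–C5. C4 and C5 arise together: their relative configuration (formyl cis to C6, methyl cis to H-5) should follow from the endo orientation of the coordinated formyl group (Alder rule) toward the (E)-disposed C10=C5 terminus, and their absolute configuration from the catalyst, which shields one face of the enal. The step needs the regiochemistry that puts quaternary C4 next to C5; the ring substituent at the C5 terminus should make the unsubstituted vinyl terminus C2 the nucleophilic end that attacks the β-carbon C3 of the activated enal. The dioxolane keeps the C8 carbonyl out of conjugation, so 8 offers a single diene and is achiral, which leaves all facial control to the catalyst.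

Step 6
Reactants: 10 the aldehyde of step 5
Product: 11 (1'S,8a'R)-1'-methyl-2',3',5',7',8',8a'-hexahydro-1'H-spiro[1,3-dioxolane-2,6'-naphthalene]-1'-carboxylic acid
Conditions: NaClO2, NaH2PO4, 2-methylbut-2-ene, t-BuOH/H2O, 0 °C → rt
Reagents that add atoms: sodium chlorite, [Na+].[O-]Cl=O
Why: Pinnick oxidation of the non-enolisable neopentyl aldehyde; the scavenger removes hypochlorite so the C1=C10 alkene is spared, and the buffered medium should spare the dioxolane.

Step 7
Reactants: 11 the acid of step 6
Product: 12 2-(trimethylsilyl)ethyl (1'S,8a'R)-1'-methyl-2',3',5',7',8',8a'-hexahydro-1'H-spiro[1,3-dioxolane-2,6'-naphthalene]-1'-carboxylate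
Conditions: 2-(trimethylsilyl)ethanol, PPh3, DIAD, THF, 0 °C → rt
Reagents that add atoms: 2-(trimethylsilyl)ethanol, C[Si](C)(C)CCO
Why: Mitsunobu esterification, in which the hindered carboxylate is only the nucleophile toward the activated primary alcohol; the silylethyl ester masks C19 orthogonally to the later C15 methyl ester.

Step 8
Reactants: 12 the silylethyl ester of step 7
Product: 14 2-(trimethylsilyl)ethyl (1S,8aR)-1-methyl-6-oxo-1,2,3,4,6,7,8,8a-octahydronaphthalene-1-carboxylate (enone C8=O, C9=C10), via deconjugated ketone 13 (not isolated)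
Conditions: 2 M aq HCl, THF, rt
Reagents that add atoms: water, O
Why: Acid hydrolysis of the dioxolane gives the β,γ-unsaturated ketone 13, which should tautomerise through its dienol to the conjugated enone (as in the hydrolysis of Birch-derived enol ethers to cyclohexenones), while γ-enolisation toward the hindered C5–H is slow, so C5 is kept.

Step 9
Reactants: 14 the enone of step 8; 3 methyl (3S)-5-iodo-3-methylpentanoate
Product: 16 2-(trimethylsilyl)ethyl (1S,4aR,5S,8aR)-5-[(3R)-5-methoxy-3-methyl-5-oxopentyl]-1,4a-dimethyl-6-oxodecahydronaphthalene-1-carboxylate, via lithium enolate 15 (not isolated)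
Conditions: Me2CuLi (1.3 equiv, from CuI and MeLi), Et2O, −40 °C → 0 °C; then HMPA, 3 (3 equiv), THF, −40 °C → rt; aq NH4Cl
Reagents that add atoms: lithium dimethylcuprate, [Li+].C[Cu-]C
Why: Conjugate addition of the Gilman reagent to C10 from the face opposite the axial C19 ester should give the cis ring fusion (the usual outcome for ring-fusion octalones), and the regiospecific enolate 15 should then be C-alkylated at C9 by kinetically controlled axial attack trans to C1, that is cis to the new C10 methyl, because the other face is blocked by the syn-axial C5–C4 bond and its quaternary C4.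

Step 10
Reactants: 16 the keto diester of step 9
Product: 17 2-(trimethylsilyl)ethyl (1S,4aS,5R,8aR)-5-[(3R)-5-methoxy-3-methyl-5-oxopentyl]-1,4a-dimethyl-6-methylidenedecahydronaphthalene-1-carboxylate
Conditions: Zn, CH2Br2, TiCl4, THF/CH2Cl2, 0 °C → rt
Reagents that add atoms: dibromomethane, BrCBr
Why: Takai–Lombardo methylenation, whose non-basic gem-dimetallic reagent should convert the hindered, epimerisable C8 ketone to the exocyclic alkene without enolisation and without touching either ester.

Step 11
Reactants: 17 the methylidene diester of step 10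
Product: 18 (1S,4aS,5R,8aR)-5-[(3R)-5-methoxy-3-methyl-5-oxopentyl]-1,4a-dimethyl-6-methylidenedecahydronaphthalene-1-carboxylic acid (target)
Conditions: TBAF, THF, rt; aq NH4Cl
Reagents that add atoms: none
Why: Fluoride-induced β-elimination of the 2-(trimethylsilyl)ethyl ester (loss of ethene and Me3SiF) frees the C19 acid, while the C15 methyl ester and the 1,1-disubstituted alkene should stay intact.

Compound list
1 | methyl hydrogen (R)-3-methylglutarate [(3R)-5-methoxy-3-methyl-5-oxopentanoic acid] | OC(=O)C[C@@H](C)CC(=O)OC | starting material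
2 | methyl (3R)-5-hydroxy-3-methylpentanoate | OCC[C@@H](C)CC(=O)OC | intermediate
3 | methyl (3S)-5-iodo-3-methylpentanoate | ICC[C@@H](C)CC(=O)OC | intermediate
4 | 1,4-dioxaspiro[4.5]decan-7-one | O=C1CCCC2(C1)OCCO2 | starting material
5 | lithium 1,4-dioxaspiro[4.5]dec-7-en-7-olate | [Li+].[O-]C1=CCCC2(C1)OCCO2 | intermediate
6 | 1,4-dioxaspiro[4.5]dec-7-en-7-yl trifluoromethanesulfonate | O=S(=O)(OC1=CCCC2(C1)OCCO2)C(F)(F)F | intermediate
7 | 2-ethenyl-4,4,5,5-tetramethyl-1,3,2-dioxaborolane | C=CB1OC(C)(C)C(C)(C)O1 | starting material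
8 | 7-ethenyl-1,4-dioxaspiro[4.5]dec-7-ene | C=CC1=CCCC2(C1)OCCO2 | intermediate
9 | methacrolein (2-methylprop-2-enal) | C=C(C)C=O | starting material
10 | (1'S,8a'R)-1'-methyl-2',3',5',7',8',8a'-hexahydro-1'H-spiro[1,3-dioxolane-2,6'-naphthalene]-1'-carbaldehyde | O1CCOC12CC[C@@H]3C(=CCC[C@]3(C)C=O)C2 | intermediate
11 | (1'S,8a'R)-1'-methyl-2',3',5',7',8',8a'-hexahydro-1'H-spiro[1,3-dioxolane-2,6'-naphthalene]-1'-carboxylic acid | O1CCOC12CC[C@@H]3C(=CCC[C@]3(C)C(=O)O)C2 | intermediate
12 | 2-(trimethylsilyl)ethyl (1'S,8a'R)-1'-methyl-2',3',5',7',8',8a'-hexahydro-1'H-spiro[1,3-dioxolane-2,6'-naphthalene]-1'-carboxylate | O1CCOC12CC[C@@H]3C(=CCC[C@]3(C)C(=O)OCC[Si](C)(C)C)C2 | intermediate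
13 | 2-(trimethylsilyl)ethyl (1S,8aR)-1-methyl-6-oxo-1,2,3,5,6,7,8,8a-octahydronaphthalene-1-carboxylate (C1=C10 alkene, not isolated) | O=C1CC[C@@H]2C(=CCC[C@]2(C)C(=O)OCC[Si](C)(C)C)C1 | intermediate
14 | 2-(trimethylsilyl)ethyl (1S,8aR)-1-methyl-6-oxo-1,2,3,4,6,7,8,8a-octahydronaphthalene-1-carboxylate | O=C1CC[C@@H]2C(=C1)CCC[C@]2(C)C(=O)OCC[Si](C)(C)C | intermediate
15 | lithium enolate (O–Li on C8, C8=C9) of the cis-fused conjugate adduct, C10 methyl cis to H-5 (not isolated) | [Li+].[O-]C1=C[C@]2(C)CCC[C@](C)(C(=O)OCC[Si](C)(C)C)[C@@H]2CC1 | intermediate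
16 | 2-(trimethylsilyl)ethyl (1S,4aR,5S,8aR)-5-[(3R)-5-methoxy-3-methyl-5-oxopentyl]-1,4a-dimethyl-6-oxodecahydronaphthalene-1-carboxylate | O=C1CC[C@@H]2[C@@](C)(CCC[C@]2(C)C(=O)OCC[Si](C)(C)C)[C@@H]1CC[C@@H](C)CC(=O)OC | intermediate
17 | 2-(trimethylsilyl)ethyl (1S,4aS,5R,8aR)-5-[(3R)-5-methoxy-3-methyl-5-oxopentyl]-1,4a-dimethyl-6-methylidenedecahydronaphthalene-1-carboxylate | C=C1CC[C@@H]2[C@@](C)(CCC[C@]2(C)C(=O)OCC[Si](C)(C)C)[C@@H]1CC[C@@H](C)CC(=O)OC | intermediate
18 | (1S,4aS,5R,8aR)-5-[(3R)-5-methoxy-3-methyl-5-oxopentyl]-1,4a-dimethyl-6-methylidenedecahydronaphthalene-1-carboxylic acid | C=C1CC[C@@H]2[C@@](C)(CCC[C@]2(C)C(=O)O)[C@@H]1CC[C@@H](C)CC(=O)OC | target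

Total step count: 11. Longest linear sequence: 9 steps (steps 3 to 11); steps 1 and 2 make the side-chain iodide.

Steps most likely to fail

First risk, step 5: the bulky catalyst–methacrolein complex may discriminate the enal faces poorly, or turn over slowly, with this 1,2-disubstituted semicyclic diene. The fallback sets out from diene 8 and methacrolein 9 and comes back at acid 11. An achiral Lewis acid (Me2AlCl, 20 mol %, CH2Cl2, −78 °C) should give the racemic aldehyde F1 by the same endo cycloaddition. Pinnick oxidation then gives the racemic acid F2 under the conditions of step 6. Classical resolution follows by crystallisation of the 1-phenylethylammonium salt of acid 11 F3 (the amine's enantiomer chosen so that this salt separates) from the mixture of salts, and acidification with 1 M HCl gives 11.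

Second risk, step 9: C-alkylation of the hindered C9 enolate by the unactivated primary iodide may be slow, so that proton transfer, enolate equilibration toward C7 and consumption of the iodide by residual cuprate compete. The fallback sets out from enone 14 and alcohol 2 and comes back at 16. Alcohol 2 is oxidised (Dess–Martin periodinane, CH2Cl2) to methyl (3R)-3-methyl-5-oxopentanoate F4 as the electrophile. Enolate 15, made as before, is trapped at −78 °C with this far more reactive partner, which should approach the same face of C9 and give the aldol adduct F5 as a mixture at C11 only. 1,1'-Thiocarbonyldiimidazole (DMAP, CH2Cl2, rt) converts the C11 hydroxyl into the imidazole-1-carbothioate F6 without base strong enough to epimerise C9. Barton–McCombie deoxygenation (Bu3SnH, AIBN, toluene, 80 °C) then removes the C11 oxygen under neutral radical conditions and gives 16.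

Third risk, step 10: methylenation of the C8 carbonyl, flanked by the C9 chain and close to the quaternary C10, may stall, with reductive side reactions of the ketone by the low-valent titanium–zinc reagent. The fallback sets out from 16 and comes back at 17 by a Peterson olefination. (Trimethylsilyl)methyllithium pre-mixed with CeCl3 (THF, −78 °C) should add to the ketone in preference to the esters and give the β-hydroxysilane F7 as a mixture at C8. KHMDS (THF, 0 °C) then induces syn-elimination to 17.

Further compounds
F1 | step 5 | racemic aldehyde rac-10 (relative configuration as in 10, one enantiomer drawn) | O1CCOC12CC[C@@H]3C(=CCC[C@]3(C)C=O)C2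
F2 | step 5 | racemic acid rac-11 (relative configuration as in 11, one enantiomer drawn) | O1CCOC12CC[C@@H]3C(=CCC[C@]3(C)C(=O)O)C2
F3 | step 5 | 1-phenylethylammonium salt of acid 11 (one amine enantiomer, its stereochemistry not shown) | O1CCOC12CC[C@@H]3C(=CCC[C@]3(C)C(=O)[O-])C2.CC([NH3+])c1ccccc1
F4 | step 9 | methyl (3R)-3-methyl-5-oxopentanoate | O=CC[C@@H](C)CC(=O)OC
F5 | step 9 | aldol adduct of enolate 15 and F4 (β-hydroxy ketone, C9 as in 16, mixture at C11) | O=C1CC[C@@H]2[C@@](C)(CCC[C@]2(C)C(=O)OCC[Si](C)(C)C)[C@@H]1C(O)C[C@@H](C)CC(=O)OC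
F6 | step 9 | C11 O-(imidazole-1-carbothioyl) derivative of F5 (mixture at C11) | O=C1CC[C@@H]2[C@@](C)(CCC[C@]2(C)C(=O)OCC[Si](C)(C)C)[C@@H]1C(OC(=S)n1ccnc1)C[C@@H](C)CC(=O)OC
F7 | step 10 | β-hydroxysilane from addition of the (trimethylsilyl)methyl group to C8 of 16 (mixture at C8) | C[Si](C)(C)CC1(O)CC[C@@H]2[C@@](C)(CCC[C@]2(C)C(=O)OCC[Si](C)(C)C)[C@@H]1CC[C@@H](C)CC(=O)OC
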